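## Analysis of the target

Target 22 is a (2S)-flavanone, 2-(2,2-dimethyl-2H-chromen-6-yl)-5,7-dihydroxy-6,8-bis(3-methylbut-2-enyl)chroman-4-one. Ring A is a hexasubstituted benzene: C5 and C7 carry hydroxyls, C6 and C8 carry prenyl chains, and C4a and C8a are fused to ring C, the dihydropyranone with the C4 ketone. Ring B carries a fused 2,2-dimethylpyran (ring D) and is bonded through its C6 to C2 of ring C. C2 is the only stereocentre (S, the usual flavanone configuration); it is benzylic and β to the ketone through O1, so retro-oxa-Michael opening to a 2'-hydroxychalcone erases it under base and, more slowly, under hot acid. The sensitive groups are the two trisubstituted alkenes ortho to phenols (acid closes them to chromans), the cis styrenyl alkene of ring D (acid, electrophiles, metathesis catalysts) and the electron-rich free phenols. The difficulty is twofold: two prenyl groups must sit at defined carbons of a fully substituted ring A without O/C mixtures or 1,1-dimethylallyl isomers, and C2 must be created late and irreversibly. The strategy rests on one feature: in a 5,7-dioxygenated chromone, C6 and C8 are the only ring A carbons bearing hydrogen, and each lies ortho or para to O5 and O7, which is exactly the reach of [3,3] allyl shifts from oxygen to carbon.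

## Retrosynthetic reasoning

22 ⇒ 21. The two phenols are masked last as methoxymethyl ethers, so the final operation cuts two O–CH2 acetal bonds. Free phenols flanked by prenyl groups would interfere with the metal-mediated C–C bond formation before it. An acetal comes off under mild acid without base, which is what the C2 stereocentre tolerates best.

21 ⇒ 12 + 20. The C2–aryl bond is cut. It is the only bond at the stereocentre that divides the molecule into two fragments of similar size, and it leaves ring C intact as chromone 12 with the C4 ketone already at the right oxidation level. The forward reaction is an enantioselective 1,4-addition of boronic acid 20 to C2 of 12. It forms a C–C bond irreversibly, so C2 is never set by a reversible C–O ring closure.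

20 ⇒ 17 ⇒ 15 ⇒ 13 + 14. The C–B bond goes back to the C–Br bond of 17. Ring D of 17 is opened at C4a–C4 and O1–C2 to the aryl propargyl ether 15 (propargyl Claisen, hydrogen shift, electrocyclisation), which comes from 13 and 14. The two ortho positions of 15 are equivalent, so the ring can close in only one way.

12 ⇒ 11 ⇒ 9 + 10. After removal of the acetals, each prenyl group is cut at its C=C bond by a metathesis transform, which gives the diallyl compound 9 and alkene 10. This is done on purpose: an unsubstituted allyl group is unchanged by allylic inversion, a prenyl group is not. The metathesis is placed before fragment 20 arrives because the ring D alkene would compete.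

9 ⇒ 5 (key disconnection). The C6–CH2 and C8–CH2 bonds are cut and both allyl groups are returned to O5 and O7. The forward reaction has to move two allyl groups from oxygen to the two free ring carbons. Every route across ring A ends at the same compound, because an allyl group that reaches an occupied C6 is relayed to C8.

5 ⇒ 3 ⇒ 1 + 2. Ring C of 5 is cut at O1–C2 and C2–C3, which takes out one carbon and leaves the acetyl group of 3. The two O–allyl bonds then go back to 1 and two molecules of 2. Allylation is placed before ring formation so that only the chelated phenol, which is needed for the closure, is free when the one-carbon unit for C2 is brought in. The reagent for that condensation can otherwise methylate unchelated phenols.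

## Alternatives that were turned down

Alternative 1: ortho-quinone methide cycloaddition. Ring C is cut at O1–C2 and C3–C4. In the forward step, salicylaldehyde A2 and trimethyl orthoformate A4 would condense under a chiral phosphoric acid to the 4-methoxy ortho-quinone methide A5. This would add styrene A3 in a formal [4+2] cycloaddition and give the 4-methoxychromane A1.
- For: ring C and the C2 stereocentre are made in one convergent step, and on that point it is stronger than the chosen route, which needs a separate step for C2.
- Against: A2 is already a hexasubstituted benzene with both prenyl groups, so the ring A problem is only moved to an earlier, unspecified sequence.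
- Against: the Brønsted acid meets a free phenol ortho to a prenyl group (chroman formation) and two acetals.
- Against: A3 offers two styrenyl alkenes, the vinyl group and the ring D alkene.
- Against: A1 is at the wrong oxidation level at C4, so ether cleavage and oxidation to the ketone must follow in the presence of three electron-rich alkenes.
- Comparison: the chosen route carries the C4 ketone from the first ring-forming step and builds ring A from two cheap compounds. It pays with one more step for C2.

Alternative 2: aryne insertion into a cinnamic acid C–O bond. The C8a–O1 and C4a–C4 bonds are cut. In the forward step CsF would convert silylaryl triflate A7 into aryne A8. The carboxylate of acid A9 would add at C8a, and the acyl group would shift to C4a to give chalcone A6.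
- For: the conditions are mild, the coupling is convergent, and the C5 acetal should direct the nucleophile to the remote aryne carbon, so the regiochemistry is plausible.
- Against: A7 is a benzene with six different substituents and needs a long preparation that again presupposes solved prenylation.
- Against: the triple bond of A8 sits next to a prenyl group and could be consumed by an intramolecular ene reaction.
- Against: the key step makes no ring and no stereocentre. Closing A6 to 21 enantioselectively is a reversible oxa-Michael addition, for which such unactivated substrates lack dependable asymmetric catalysis.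
- Comparison: it is equal in convergence, but the chosen route controls C2 through an irreversible C–C bond formation.

Alternative 3: carbonylative alkyne annulation. The C4a–C4, C4–C3 and O1–C2 bonds are cut. Iodophenol A11, carbon monoxide A13 and alkyne A12 would combine under PdCl2(PPh3)2 and a secondary amine to give flavone A10.
- For: three bonds and ring C form in one step from three components, which is better bond economy than any single step of the chosen route.
- Against: oxidative addition of zerovalent palladium into the di-ortho-substituted, electron-rich C–I bond of A11 is slow.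
- Against: closure of the phenol oxygen in the 5-exo mode competes with the 6-endo mode that ring C needs.
- Against: A11 again needs both prenyl groups in place.
- Against: A10 has no stereocentre. C2 would have to come from an enantioselective 1,4-reduction of the C2=C3 bond next to three other alkenes. Hydrogenation is excluded, and a ligated CuH reduction of this vinylogous ester is not dependable.
- Comparison: the chosen route reaches the same ring C from a chromone and adds the aryl group with control of C2 in one step.

Key step: step 3

Assumption: the facial sense of the Pd(OCOCF3)2/pyridine–oxazoline catalyst on the chromone is taken to follow that on β-substituted cyclic enones; the ligand antipode is exchanged if a first run shows the opposite sense.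

## Route

Step 1
Reactants: 1 2,4,6-trihydroxyacetophenone; 2 allyl bromide
Product: 3 1-[2,4-bis(allyloxy)-6-hydroxyphenyl]ethanone
Conditions: allyl bromide (2.2 equiv in all), K2CO3, acetone, reflux
Reagents that add atoms: allyl bromide (second equivalent of 2), C=CCBr
Why: Twofold Williamson ether synthesis that consumes two molecules of 2, one for each new O–allyl bond. The para hydroxyl and one ortho hydroxyl are alkylated, while the second ortho hydroxyl stays locked in its hydrogen bond to the acetyl carbonyl, and a weak base in acetone favours O- over C-allylation.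

Step 2
Reactants: 3 1-[2,4-bis(allyloxy)-6-hydroxyphenyl]ethanone
Product: 5 5,7-bis(allyloxy)-4H-chromen-4-one, via enaminone 4 (not isolated)
Conditions: Me2NCH(OMe)2, PhMe, 100 °C; then conc. HCl, CH2Cl2, rt
Reagents that add atoms: N,N-dimethylformamide dimethyl acetal, COC(OC)N(C)C
Why: Enaminone route to chromones: condensation of the methyl ketone with the amide acetal gives 4, and acid then triggers oxa-Michael addition of the chelated phenol and loss of dimethylamine; allyl aryl ethers are inert to both stages.

Step 3
Reactants: 5 5,7-bis(allyloxy)-4H-chromen-4-one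
Product: 9 6,8-diallyl-5,7-dihydroxy-4H-chromen-4-one, via 8-allyl-5-allyloxy-7-hydroxychromone 6 (not isolated), via 6-allyl-7-allyloxy-5-hydroxychromone 7 (not isolated), via 6-allyl-5-allyloxy-7-hydroxychromone 8 (not isolated)
Conditions: PhNEt2, 200 °C, Ar (sealed tube)
Reagents that add atoms: none
Why: Two thermal aromatic Claisen rearrangements, each a concerted [3,3] shift through a chair-like transition state followed by enolisation of the 2,4-cyclohexadienone to the phenol. The O5 allyl group can reach only C6, because its other ortho carbon C4a is quaternary, while the O7 allyl group can reach C8 or C6, so the mono-shifted phenols 6, 7 and 8 are all possible way stations. Where the second allyl group arrives at a C6 that is already substituted, the dienone cannot enolise and instead passes the group on by a Cope [3,3] shift to C8, which is para to O5, or falls back to the ether; a shift from O7 through C6 to C4a only gives a blocked dienone that reverts. Because an unsubstituted allyl group is its own allylic transpose, one or two inversions leave the same CH2–CH=CH2 chain, so every pathway drains into 9. The closest known reaction type is the ortho and para Claisen rearrangement of allyl aryl ethers of 5- and 7-oxygenated chromones, flavones and ortho-hydroxyacetophenones. No ring is closed and no stereocentre is formed. The selectivity needed is regiochemical only, and the substrate secures it: C6 and C8 are the sole ring A carbons bearing hydrogen, and rearomatisation plus the hydrogen bond from the new 5-OH to the C4 carbonyl make 9 the thermodynamic sink. The basic amine solvent keeps the medium free of acid, which would otherwise close an ortho-allylphenol onto its alkene.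

Step 4
Reactants: 9 6,8-diallyl-5,7-dihydroxy-4H-chromen-4-one; 10 2-methylbut-2-ene
Product: 11 5,7-dihydroxy-6,8-bis(3-methylbut-2-enyl)-4H-chromen-4-one
Conditions: second-generation Grubbs catalyst RuCl2(=CHPh)(PCy3)(H2IMes) (5 mol %), 2-methylbut-2-ene (large excess), CH2Cl2, 40 °C, sealed tube
Reagents that add atoms: 2-methylbut-2-ene (second equivalent of 10), CC=C(C)C
Why: Twofold olefin cross-metathesis in which each terminal allyl arene exchanges its CH2 terminus for the isopropylidene unit of one molecule of 10 and propene escapes. The push–pull C2=C3 bond of the chromone is too electron-poor and too hindered to engage the catalyst.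

Step 5
Reactants: 11 5,7-dihydroxy-6,8-bis(3-methylbut-2-enyl)-4H-chromen-4-one
Product: 12 5,7-bis(methoxymethoxy)-6,8-bis(3-methylbut-2-enyl)-4H-chromen-4-one
Conditions: NaH (2.5 equiv), MeOCH2Cl (2.5 equiv), DMF, 0 °C to rt
Reagents that add atoms: chloromethyl methyl ether, COCCl
Why: O-alkylation of both phenoxides with the chloromethyl ether; full deprotonation with NaH breaks the chelate of the 5-OH, and a non-nucleophilic base leaves the base-sensitive C2 of the chromone alone.

Step 6
Reactants: 13 4-bromophenol; 14 3-chloro-3-methylbut-1-yne
Product: 15 1-bromo-4-[(2-methylbut-3-yn-2-yl)oxy]benzene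
Conditions: K2CO3, KI, CuI (cat.), acetone, reflux
Reagents that add atoms: none
Why: Copper-assisted O-propargylation of a phenoxide by a tertiary propargylic chloride, the standard entry to aryl 1,1-dimethylpropargyl ethers; CuI activates the terminal alkyne so that chloride leaves readily and the phenoxide attacks the tertiary carbon.

Step 7
Reactants: 15 1-bromo-4-[(2-methylbut-3-yn-2-yl)oxy]benzene
Product: 17 6-bromo-2,2-dimethyl-2H-chromene, via allenylphenol 16 (not isolated)
Conditions: PhNEt2, 190 °C
Reagents that add atoms: none
Why: Propargyl Claisen rearrangement to the ortho-allenylphenol 16, then 1,5-hydrogen shift to an ortho-quinone methide and 6π oxa-electrocyclisation; both ortho carbons of 15 are equivalent, so only one chromene can form.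

Step 8
Reactants: 17 6-bromo-2,2-dimethyl-2H-chromene
Product: 20 (2,2-dimethyl-2H-chromen-6-yl)boronic acid, via aryllithium 18 (not isolated), via lithium aryltriisopropoxyborate 19 (not isolated)
Conditions: n-BuLi, THF, −78 °C; B(OiPr)3, −78 °C to rt; 1 M HCl, 0 °C
Reagents that add atoms: triisopropyl borate, CC(C)OB(OC(C)C)OC(C)C; water, O
Why: Bromine–lithium exchange, trapping of the aryllithium by the borate ester and brief cold hydrolysis of the ate complex; the chromene alkene is inert to n-BuLi at −78 °C and survives a short contact with dilute acid.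

Step 9
Reactants: 12 5,7-bis(methoxymethoxy)-6,8-bis(3-methylbut-2-enyl)-4H-chromen-4-one; 20 (2,2-dimethyl-2H-chromen-6-yl)boronic acid
Product: 21 (2S)-2-(2,2-dimethyl-2H-chromen-6-yl)-5,7-bis(methoxymethoxy)-6,8-bis(3-methylbut-2-enyl)chroman-4-one
Conditions: Pd(OCOCF3)2 (5 mol %), (R)-t-BuPyOX (6 mol %), NH4PF6 (30 mol %), H2O (5 equiv), ClCH2CH2Cl, 60 °C
Reagents that add atoms: none
Why: Asymmetric conjugate addition of an arylboronic acid to a chromone under cationic divalent palladium: transmetalation, enantio-determining insertion of C2=C3 into the aryl–palladium bond with the aryl group going to C2, and protonolysis of the resulting enolate by water. The tert-butyl group of the (R)-pyridine–oxazoline ligand is expected to direct the aryl group to the Re face of C2, which gives 2S, and the near-neutral medium avoids base-induced opening of ring C.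

Step 10
Reactants: 21 (2S)-2-(2,2-dimethyl-2H-chromen-6-yl)-5,7-bis(methoxymethoxy)-6,8-bis(3-methylbut-2-enyl)chroman-4-one
Product: 22 (2S)-2-(2,2-dimethyl-2H-chromen-6-yl)-5,7-dihydroxy-6,8-bis(3-methylbut-2-enyl)chroman-4-one
Conditions: HCl (1 M in MeOH), 40 °C
Reagents that add atoms: none
Why: Acid-catalysed transacetalisation of both methoxymethyl ethers to methanol, the C5 ether being assisted by the peri carbonyl; dilute acid at moderate temperature without base is chosen to spare the prenyl and chromene alkenes and the C2 configuration.

## Compound list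

1 | 2,4,6-trihydroxyacetophenone | CC(=O)c1c(O)cc(O)cc1O | starting material
2 | allyl bromide | C=CCBr | starting material
3 | 1-[2,4-bis(allyloxy)-6-hydroxyphenyl]ethanone | CC(=O)c1c(O)cc(OCC=C)cc1OCC=C | intermediate
4 | (E)-1-[2,4-bis(allyloxy)-6-hydroxyphenyl]-3-(dimethylamino)prop-2-en-1-one | CN(C)/C=C/C(=O)c1c(O)cc(OCC=C)cc1OCC=C | intermediate
5 | 5,7-bis(allyloxy)-4H-chromen-4-one | C=CCOc1cc(OCC=C)c2c(c1)OC=CC2=O | intermediate
6 | 8-allyl-5-(allyloxy)-7-hydroxy-4H-chromen-4-one | C=CCOc1cc(O)c(CC=C)c2c1C(=O)C=CO2 | intermediate
7 | 6-allyl-7-(allyloxy)-5-hydroxy-4H-chromen-4-one | C=CCOc1cc2c(c(O)c1CC=C)C(=O)C=CO2 | intermediate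
8 | 6-allyl-5-(allyloxy)-7-hydroxy-4H-chromen-4-one | C=CCOc1c(CC=C)c(O)cc2c1C(=O)C=CO2 | intermediate
9 | 6,8-diallyl-5,7-dihydroxy-4H-chromen-4-one | C=CCc1c(O)c(CC=C)c2c(c1O)C(=O)C=CO2 | intermediate
10 | 2-methylbut-2-ene | CC=C(C)C | starting material
11 | 5,7-dihydroxy-6,8-bis(3-methylbut-2-enyl)-4H-chromen-4-one | CC(C)=CCc1c(O)c(CC=C(C)C)c2c(c1O)C(=O)C=CO2 | intermediate
12 | 5,7-bis(methoxymethoxy)-6,8-bis(3-methylbut-2-enyl)-4H-chromen-4-one | CC(C)=CCc1c(OCOC)c(CC=C(C)C)c2c(c1OCOC)C(=O)C=CO2 | intermediate
13 | 4-bromophenol | Oc1ccc(Br)cc1 | starting material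
14 | 3-chloro-3-methylbut-1-yne | C#CC(C)(C)Cl | starting material
15 | 1-bromo-4-[(2-methylbut-3-yn-2-yl)oxy]benzene | C#CC(C)(C)Oc1ccc(Br)cc1 | intermediate
16 | 4-bromo-2-(3-methylbuta-1,2-dienyl)phenol | CC(C)=C=Cc1cc(Br)ccc1O | intermediate
17 | 6-bromo-2,2-dimethyl-2H-chromene | CC1(C)C=Cc2cc(Br)ccc2O1 | intermediate
18 | (2,2-dimethyl-2H-chromen-6-yl)lithium | [Li]c1ccc2OC(C)(C)C=Cc2c1 | intermediate
19 | lithium (2,2-dimethyl-2H-chromen-6-yl)tri(propan-2-yloxy)borate | [Li+].CC(C)O[B-](OC(C)C)(OC(C)C)c1ccc2OC(C)(C)C=Cc2c1 | intermediate
20 | (2,2-dimethyl-2H-chromen-6-yl)boronic acid | OB(O)c1ccc2OC(C)(C)C=Cc2c1 | intermediate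
21 | (2S)-2-(2,2-dimethyl-2H-chromen-6-yl)-5,7-bis(methoxymethoxy)-6,8-bis(3-methylbut-2-enyl)chroman-4-one | CC(C)=CCc1c(OCOC)c(CC=C(C)C)c2c(c1OCOC)C(=O)C[C@@H](c1ccc3c(c1)C=CC(C)(C)O3)O2 | intermediate
22 | (2S)-2-(2,2-dimethyl-2H-chromen-6-yl)-5,7-dihydroxy-6,8-bis(3-methylbut-2-enyl)chroman-4-one | CC(C)=CCc1c(O)c(CC=C(C)C)c2c(c1O)C(=O)C[C@@H](c1ccc3c(c1)C=CC(C)(C)O3)O2 | target

## Step count and least certain steps

Total: 10 steps. Longest linear sequence: 7 steps (1, 2, 3, 4, 5, 9, 10); the boronic acid branch (6, 7, 8) has 3 steps.

**Risk at step 3 (key step).**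
- Risk: migration of one allyl group may stay incomplete, above all where the relay through the crowded C6 dienone is needed.
- Risk: a freed phenol may cyclise onto its ortho allyl group if traces of acid form at 200 °C.
- Risk: the pyranone may degrade through attack at C2 during long heating.
- Fallback: the double shift is moved one stage back, where no pyranone is exposed to the heat. Setting out from 3, heating in PhNEt2 should give 1-(3,5-diallyl-2,4,6-trihydroxyphenyl)ethanone F1 by the same ortho/para logic, since C3 and C5 of the acetophenone are its only free ring carbons. Chloromethyl methyl ether and iPr2NEt then cap two phenols to give 1-[3,5-diallyl-2-hydroxy-4,6-bis(methoxymethoxy)phenyl]ethanone F2, the chelated hydroxyl staying free. The amide acetal converts F2 to (E)-1-[3,5-diallyl-2-hydroxy-4,6-bis(methoxymethoxy)phenyl]-3-(dimethylamino)prop-2-en-1-one F3. HCl in methanol closes the pyranone and removes both acetals in the same flask, which returns the route to 9.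

**Risk at step 9.**
- Risk: insertion may be slow, because the 5,7-dioxygenated chromone is a weak acceptor and C8 carries a chain next to O1.
- Risk: the electron-rich boronic acid may be lost by protodeboronation or homocoupling.
- Risk: the ring D alkene or a prenyl alkene may bind the cationic divalent palladium.
- Risk: facial selectivity may be poor or of the opposite sense.
- Fallback: the C2–aryl bond formation is replaced by an aldol/oxa-Michael sequence with resolution. Setting out from 12, aqueous NaOH in ethanol opens the pyranone by hydroxide attack at C2 and retro-Claisen loss of formate to give 1-[2-hydroxy-4,6-bis(methoxymethoxy)-3,5-bis(3-methylbut-2-enyl)phenyl]ethanone F4. Bromide 17 is converted with n-BuLi and DMF to 2,2-dimethyl-2H-chromene-6-carbaldehyde F5. Claisen–Schmidt condensation of F4 and F5 (KOH, EtOH) gives (E)-1-[2-hydroxy-4,6-bis(methoxymethoxy)-3,5-bis(3-methylbut-2-enyl)phenyl]-3-(2,2-dimethyl-2H-chromen-6-yl)prop-2-en-1-one F6, the same compound as A6. NaOAc in refluxing ethanol closes ring C to racemic 2-(2,2-dimethyl-2H-chromen-6-yl)-5,7-bis(methoxymethoxy)-6,8-bis(3-methylbut-2-enyl)chroman-4-one F7. Preparative HPLC on a chiral stationary phase then gives 21, where the route is rejoined. The (2R)-enantiomer F8 can be recycled by base-induced opening back to F6.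

**Risk at step 10.**
- Risk: a prenyl group may cyclise onto the freed ortho phenol under acid.
- Risk: methanol may add to the ring D or prenyl alkenes.
- Risk: C2 may epimerise through acid-promoted opening of ring C.
- Fallback: the acid-labile acetals are replaced by allyl ethers that leave under neutral conditions. Setting out from 11, allyl bromide 2 and K2CO3 in DMF should give 5,7-bis(allyloxy)-6,8-bis(3-methylbut-2-enyl)-4H-chromen-4-one F9. Addition of 20 under the conditions of step 9 should give (2S)-5,7-bis(allyloxy)-2-(2,2-dimethyl-2H-chromen-6-yl)-6,8-bis(3-methylbut-2-enyl)chroman-4-one F10. Pd(PPh3)4 (zerovalent palladium) with N-methylaniline in THF at rt transfers both allyl groups to the amine and gives 22 directly, which is where this detour comes back to the route.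

**Risk at step 4.**
- Risk: metal hydride species derived from RuCl2(=CHPh)(PCy3)(H2IMes) may move an allyl double bond into conjugation with ring A, and metathesis of that isomer would shorten the chain by one carbon.
- Risk: conversion of the second allyl group may be incomplete.
- Risk: self-metathesis may compete.
- Fallback: the chain is extended by cleavage and olefination. Setting out from 9, NaH and chloromethyl methyl ether give 6,8-diallyl-5,7-bis(methoxymethoxy)-4H-chromen-4-one F11. OsO4 (cat.) with NaIO4 and 2,6-lutidine in dioxane–water cleaves both terminal alkenes to 2,2'-[5,7-bis(methoxymethoxy)-4-oxo-4H-chromene-6,8-diyl]diacetaldehyde F12. A Wittig reaction with isopropylidenetriphenylphosphorane (from isopropyltriphenylphosphonium iodide and n-BuLi, THF, −78 °C) then gives 12, where the route is rejoined. The low temperature and exact stoichiometry are meant to keep the ylide away from C2 of the chromone.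

## Further compounds

F1 | step 3 | 1-(3,5-diallyl-2,4,6-trihydroxyphenyl)ethanone | CC(=O)c1c(O)c(CC=C)c(O)c(CC=C)c1O
F2 | step 3 | 1-[3,5-diallyl-2-hydroxy-4,6-bis(methoxymethoxy)phenyl]ethanone | CC(=O)c1c(O)c(CC=C)c(OCOC)c(CC=C)c1OCOC
F3 | step 3 | (E)-1-[3,5-diallyl-2-hydroxy-4,6-bis(methoxymethoxy)phenyl]-3-(dimethylamino)prop-2-en-1-one | CN(C)/C=C/C(=O)c1c(O)c(CC=C)c(OCOC)c(CC=C)c1OCOC
F4 | step 9 | 1-[2-hydroxy-4,6-bis(methoxymethoxy)-3,5-bis(3-methylbut-2-enyl)phenyl]ethanone | CC(=O)c1c(O)c(CC=C(C)C)c(OCOC)c(CC=C(C)C)c1OCOC
F5 | step 9 | 2,2-dimethyl-2H-chromene-6-carbaldehyde | O=Cc1ccc2OC(C)(C)C=Cc2c1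
F6 | step 9 | (E)-1-[2-hydroxy-4,6-bis(methoxymethoxy)-3,5-bis(3-methylbut-2-enyl)phenyl]-3-(2,2-dimethyl-2H-chromen-6-yl)prop-2-en-1-one | CC(C)=CCc1c(O)c(C(=O)/C=C/c2ccc3c(c2)C=CC(C)(C)O3)c(OCOC)c(CC=C(C)C)c1OCOC
F7 | step 9 | racemic 2-(2,2-dimethyl-2H-chromen-6-yl)-5,7-bis(methoxymethoxy)-6,8-bis(3-methylbut-2-enyl)chroman-4-one | CC(C)=CCc1c(OCOC)c(CC=C(C)C)c2c(c1OCOC)C(=O)CC(c1ccc3c(c1)C=CC(C)(C)O3)O2
F8 | step 9 | (2R)-2-(2,2-dimethyl-2H-chromen-6-yl)-5,7-bis(methoxymethoxy)-6,8-bis(3-methylbut-2-enyl)chroman-4-one | CC(C)=CCc1c(OCOC)c(CC=C(C)C)c2c(c1OCOC)C(=O)C[C@H](c1ccc3c(c1)C=CC(C)(C)O3)O2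
F9 | step 10 | 5,7-bis(allyloxy)-6,8-bis(3-methylbut-2-enyl)-4H-chromen-4-one | CC(C)=CCc1c(OCC=C)c(CC=C(C)C)c2c(c1OCC=C)C(=O)C=CO2
F10 | step 10 | (2S)-5,7-bis(allyloxy)-2-(2,2-dimethyl-2H-chromen-6-yl)-6,8-bis(3-methylbut-2-enyl)chroman-4-one | CC(C)=CCc1c(OCC=C)c(CC=C(C)C)c2c(c1OCC=C)C(=O)C[C@@H](c1ccc3c(c1)C=CC(C)(C)O3)O2
F11 | step 4 | 6,8-diallyl-5,7-bis(methoxymethoxy)-4H-chromen-4-one | C=CCc1c(OCOC)c(CC=C)c2c(c1OCOC)C(=O)C=CO2
F12 | step 4 | 2,2'-[5,7-bis(methoxymethoxy)-4-oxo-4H-chromene-6,8-diyl]diacetaldehyde | O=CCc1c(OCOC)c(CC=O)c2c(c1OCOC)C(=O)C=CO2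
A1 | alternative 1 | (2S)-4-methoxy-5,7-bis(methoxymethoxy)-6,8-bis(3-methylbut-2-enyl)-2-(2,2-dimethyl-2H-chromen-6-yl)chromane (C4 configuration open) | CC(C)=CCc1c(OCOC)c(CC=C(C)C)c2c(c1OCOC)C(OC)C[C@@H](c1ccc3c(c1)C=CC(C)(C)O3)O2
A2 | alternative 1 | 2-hydroxy-4,6-bis(methoxymethoxy)-3,5-bis(3-methylbut-2-enyl)benzaldehyde | O=Cc1c(O)c(CC=C(C)C)c(OCOC)c(CC=C(C)C)c1OCOC
A3 | alternative 1 | 6-ethenyl-2,2-dimethyl-2H-chromene | C=Cc1ccc2OC(C)(C)C=Cc2c1
A4 | alternative 1 | trimethyl orthoformate | COC(OC)OC
A5 | alternative 1 | 6-(methoxymethylidene)-3,5-bis(methoxymethoxy)-2,4-bis(3-methylbut-2-enyl)cyclohexa-2,4-dien-1-one | COC=C1C(=O)C(CC=C(C)C)=C(OCOC)C(CC=C(C)C)=C1OCOC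
A6 | alternative 2 | (E)-1-[2-hydroxy-4,6-bis(methoxymethoxy)-3,5-bis(3-methylbut-2-enyl)phenyl]-3-(2,2-dimethyl-2H-chromen-6-yl)prop-2-en-1-one | CC(C)=CCc1c(O)c(C(=O)/C=C/c2ccc3c(c2)C=CC(C)(C)O3)c(OCOC)c(CC=C(C)C)c1OCOC
A7 | alternative 2 | 3,5-bis(methoxymethoxy)-2,4-bis(3-methylbut-2-enyl)-6-(trimethylsilyl)phenyl trifluoromethanesulfonate | C[Si](C)(C)c1c(OS(=O)(=O)C(F)(F)F)c(CC=C(C)C)c(OCOC)c(CC=C(C)C)c1OCOC
A8 | alternative 2 | 1,2-didehydro-3,5-bis(methoxymethoxy)-4,6-bis(3-methylbut-2-enyl)benzene | C1#CC(OCOC)=C(CC=C(C)C)C(OCOC)=C1CC=C(C)C
A9 | alternative 2 | (E)-3-(2,2-dimethyl-2H-chromen-6-yl)prop-2-enoic acid | OC(=O)/C=C/c1ccc2OC(C)(C)C=Cc2c1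
A10 | alternative 3 | 5,7-bis(methoxymethoxy)-6,8-bis(3-methylbut-2-enyl)-2-(2,2-dimethyl-2H-chromen-6-yl)-4H-chromen-4-one | CC(C)=CCc1c(OCOC)c(CC=C(C)C)c2c(c1OCOC)C(=O)C=C(c1ccc3c(c1)C=CC(C)(C)O3)O2
A11 | alternative 3 | 2-iodo-3,5-bis(methoxymethoxy)-4,6-bis(3-methylbut-2-enyl)phenol | Oc1c(I)c(OCOC)c(CC=C(C)C)c(OCOC)c1CC=C(C)C
A12 | alternative 3 | 6-ethynyl-2,2-dimethyl-2H-chromene | C#Cc1ccc2OC(C)(C)C=Cc2c1
A13 | alternative 3 | carbon monoxide | [C-]#[O+]
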